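The plan cuts ring C (C14, C16, C18, C20, C21, C22, C28) at its oxirane: the epoxide carbons C14 and C16 are treated as a tetrasubstituted C14=C16 alkene next to the quaternary C28, and that alkene as two ketone carbonyls. One low-valent titanium coupling then forms the C14=C16 bond and closes the seven-membered ring in a single operation, with no stereocentre at stake. Its precursor is a seco-ring-C diketone: a neopentyl C14 ketone that already carries the silylated oxepane–cyclohexane half (rings A and B), and a cyclopentane (ring D) whose cis 3-oxobutyl arm ends in the C16 methyl ketone. Atom numbers follow the order of the target SMILES.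

Key step: step 22

Remark: (S)-4-(tert-butyldimethylsilyloxy)cyclopent-2-en-1-one is taken to be purchasable. C35 is carried as a triethylsilyl ether because the cyclisation of step 5 delivers it in that form.

Step 1
Reactants: 1 geranyl bromide; 2 dimethyl (2-oxopropyl)phosphonate
Product: 4 dimethyl [(5E)-6,10-dimethyl-2-oxoundeca-5,9-dien-1-yl]phosphonate, via phosphonate dianion 3 (not isolated)
Conditions: 2, NaH, THF, 0 °C; n-BuLi, 0 °C; 1, 0 °C to rt; aq. NH4Cl
Reagents that add atoms: none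
Why: γ-Alkylation of a β-ketophosphonate dianion, in which the more basic terminal carbanion displaces the allylic bromide by SN2, so the E-alkene of 1 is kept and no stereocentre is formed.

Step 2
Reactants: 4 dimethyl [(5E)-6,10-dimethyl-2-oxoundeca-5,9-dien-1-yl]phosphonate; 5 benzyloxyacetaldehyde
Product: 6 (2E,7E)-1-(benzyloxy)-8,12-dimethyltrideca-2,7,11-trien-4-one
Conditions: LiCl, i-Pr2NEt, MeCN, rt
Reagents that add atoms: none
Why: Horner–Wadsworth–Emmons olefination with LiCl and a tertiary amine should give the E-enone under conditions mild enough for the enolisable aldehyde, and it installs C12 and C13 with their oxygen handle.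

Step 3
Reactants: 6 (2E,7E)-1-(benzyloxy)-8,12-dimethyltrideca-2,7,11-trien-4-one
Product: 7 (2E)-1-(benzyloxy)-6-[(2R,3R)-3-{2-[(2R)-3,3-dimethyloxiran-2-yl]ethyl}-3-methyloxiran-2-yl]hex-2-en-4-one
Conditions: 1,2:4,5-di-O-isopropylidene-β-D-erythro-2,3-hexodiulo-2,6-pyranose (30 mol%), KHSO5, K2CO3, Bu4NHSO4, MeCN/CH2(OMe)2/aq. Na2B4O7 buffer, 0 °C
Reagents that add atoms: potassium peroxymonosulfate, [K+].[O-]S(=O)(=O)OO
Why: Shi asymmetric epoxidation, in which the chiral dioxirane formed from the D-fructose-derived ketone oxidises both electron-rich trisubstituted alkenes on the same face through a spiro transition state, setting C35 (R) and C5/C31 (R,R), while the electron-poor enone alkene does not react.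

Step 4
Reactants: 7 (2E)-1-(benzyloxy)-6-[(2R,3R)-3-{2-[(2R)-3,3-dimethyloxiran-2-yl]ethyl}-3-methyloxiran-2-yl]hex-2-en-4-one
Product: 8 {[(3Z)-6-(benzyloxy)-1-[(2R,3R)-3-{2-[(2R)-3,3-dimethyloxiran-2-yl]ethyl}-3-methyloxiran-2-yl]hex-3-en-3-yl]oxy}triethylsilane
Conditions: RhCl(PPh3)3 (1 mol%), Et3SiH, toluene, 55 °C
Reagents that add atoms: triethylsilane, CC[SiH](CC)CC
Why: Rhodium-catalysed 1,4-hydrosilylation of the enone places the (Z)-silyl enol ether regiospecifically at C8=C11, which enolisation of the saturated ketone could not guarantee, and the epoxides are inert to these neutral conditions.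

Step 5
Reactants: 8 {[(3Z)-6-(benzyloxy)-1-[(2R,3R)-3-{2-[(2R)-3,3-dimethyloxiran-2-yl]ethyl}-3-methyloxiran-2-yl]hex-3-en-3-yl]oxy}triethylsilane
Product: 9 (3R,5aR,6R,9aR)-6-[2-(benzyloxy)ethyl]-2,2,5a-trimethyl-3-(triethylsilyloxy)octahydro-1-benzoxepin-7(2H)-one
Conditions: Et3SiOTf (1.2 equiv), 2,6-di-tert-butyl-4-methylpyridine, CH2Cl2, −78 °C; Et3N, MeOH
Reagents that add atoms: triethylsilyl trifluoromethanesulfonate, CC[Si](CC)(CC)OS(=O)(=O)C(F)(F)F
Why: Lewis-acid-promoted epoxide-opening cascade (oxacyclisation, then cation–olefin carbocyclisation terminated by a silyl enol ether): silylation of the terminal epoxide lets the neighbouring epoxide oxygen attack the tertiary C2 to form the oxepane, and C11 of the enol ether then opens the epoxonium at C31 with inversion through a chair, which should give the trans ring fusion (C5, C31) from the (R,R)-epoxide, keep C35 from the (R)-epoxide and leave the C11 chain equatorial (the thermodynamic position alpha to the ketone).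

Step 6
Reactants: 9 (3R,5aR,6R,9aR)-6-[2-(benzyloxy)ethyl]-2,2,5a-trimethyl-3-(triethylsilyloxy)octahydro-1-benzoxepin-7(2H)-one
Product: 10 (3R,5aR,6R,7S,9aR)-6-[2-(benzyloxy)ethyl]-2,2,5a,7-tetramethyl-3-(triethylsilyloxy)decahydro-1-benzoxepin-7-ol
Conditions: MeLi, CeCl3, THF, −78 °C; aq. NH4Cl
Reagents that add atoms: methyllithium, [Li]C
Why: Organocerium 1,2-addition to a hindered enolisable ketone, in which axial attack is blocked by the syn-axial C31 methyl, so the methyl group should enter equatorially and leave the C8 hydroxyl axial and cis to that methyl.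

Step 7
Reactants: 10 (3R,5aR,6R,7S,9aR)-6-[2-(benzyloxy)ethyl]-2,2,5a,7-tetramethyl-3-(triethylsilyloxy)decahydro-1-benzoxepin-7-ol
Product: 11 (3R,5aR,6R,7S,9aR)-6-[2-(benzyloxy)ethyl]-2,2,5a,7-tetramethyl-3,7-bis(triethylsilyloxy)decahydro-1-benzoxepine
Conditions: Et3SiOTf, 2,6-lutidine, CH2Cl2, 0 °C
Reagents that add atoms: triethylsilyl trifluoromethanesulfonate, CC[Si](CC)(CC)OS(=O)(=O)C(F)(F)F
Why: Silylation of the hindered tertiary alcohol with a silyl triflate, so that the C8 oxygen can neither quench the organolithium of step 20 nor form a hemiketal with the C14 ketone later.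

Step 8
Reactants: 11 (3R,5aR,6R,7S,9aR)-6-[2-(benzyloxy)ethyl]-2,2,5a,7-tetramethyl-3,7-bis(triethylsilyloxy)decahydro-1-benzoxepine
Product: 12 2-[(3R,5aR,6R,7S,9aR)-2,2,5a,7-tetramethyl-3,7-bis(triethylsilyloxy)decahydro-1-benzoxepin-6-yl]ethanol
Conditions: H2 (1 atm), Pd(OH)2/C, EtOAc, rt
Reagents that add atoms: none
Why: Hydrogenolysis of the benzyl ether in ethyl acetate frees the primary C13 alcohol without touching the silyl ethers.

Step 9
Reactants: 12 2-[(3R,5aR,6R,7S,9aR)-2,2,5a,7-tetramethyl-3,7-bis(triethylsilyloxy)decahydro-1-benzoxepin-6-yl]ethanol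
Product: 13 (3R,5aR,6R,7S,9aR)-6-(2-iodoethyl)-2,2,5a,7-tetramethyl-3,7-bis(triethylsilyloxy)decahydro-1-benzoxepine
Conditions: I2, PPh3, imidazole, CH2Cl2, 0 °C to rt
Reagents that add atoms: iodine, II
Why: Appel-type iodination, in which iodide displaces the alkoxyphosphonium group of the primary alcohol by SN2, and the silylated C8 oxygen cannot cyclise onto C13.

Step 10
Reactants: 14 (S)-4-(tert-butyldimethylsilyloxy)cyclopent-2-en-1-one
Product: 15 (S)-4-(tert-butyldimethylsilyloxy)-2-iodocyclopent-2-en-1-one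
Conditions: I2, pyridine, CH2Cl2, 0 °C to rt
Reagents that add atoms: iodine, II
Why: α-Iodination of the enone by conjugate addition of pyridine, iodination of the enolate and elimination, which leaves the silyloxy-bearing carbon (the future C22) untouched.

Step 11
Reactants: 15 (S)-4-(tert-butyldimethylsilyloxy)-2-iodocyclopent-2-en-1-one
Product: 16 (S)-4-(tert-butyldimethylsilyloxy)-2-methylcyclopent-2-en-1-one
Conditions: MeZnCl, Pd(PPh3)4 (5 mol%), THF, 0 °C to rt
Reagents that add atoms: methylzinc chloride, C[Zn]Cl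
Why: Negishi coupling of the vinyl iodide puts the C26 methyl on C25 with a reagent that does not add to the enone.

Step 12
Reactants: 16 (S)-4-(tert-butyldimethylsilyloxy)-2-methylcyclopent-2-en-1-one; 17 2-(2-bromoethyl)-2,5,5-trimethyl-1,3-dioxane
Product: 19 tert-butyldimethyl{[(1S,2S)-3-methyl-2-[2-(2,5,5-trimethyl-1,3-dioxan-2-yl)ethyl]-4-(trimethylsilyloxy)cyclopent-3-en-1-yl]oxy}silane, via Grignard reagent 18 (not isolated)
Conditions: 17, Mg, THF; then 16, CuBr·SMe2 (10 mol%), Me3SiCl, THF, −78 °C; Et3N, pentane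
Reagents that add atoms: chlorotrimethylsilane, C[Si](C)(C)Cl
Why: Copper-catalysed conjugate addition of a Grignard reagent with silyl chloride trapping, in which the masked 3-oxobutyl group should add to C21 anti to the silyloxy group on C22 and the enolate is held as the C24=C25 silyl enol ether.

Step 13
Reactants: 19 tert-butyldimethyl{[(1S,2S)-3-methyl-2-[2-(2,5,5-trimethyl-1,3-dioxan-2-yl)ethyl]-4-(trimethylsilyloxy)cyclopent-3-en-1-yl]oxy}silane
Product: 22 (4R,5S)-5-hydroxy-5-methyl-4-[2-(2,5,5-trimethyl-1,3-dioxan-2-yl)ethyl]cyclopent-2-en-1-one, via silyloxy ketone 20 (not isolated), via silylated enone 21 (not isolated)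
Conditions: mCPBA (1.05 equiv), NaHCO3, CH2Cl2, −20 °C; then DBU, 0 °C to rt; aq. citric acid
Reagents that add atoms: 3-chloroperbenzoic acid, OOC(=O)c1cccc(Cl)c1
Why: Rubottom oxidation followed by E1cB elimination, in which the peracid should attack the enol ether anti to the neighbouring C21 arm so that the C25 oxygen ends trans to that arm with the methyl cis, and base then expels the beta-silyloxy group to give the C22=C23 enone.

Step 14
Reactants: 22 (4R,5S)-5-hydroxy-5-methyl-4-[2-(2,5,5-trimethyl-1,3-dioxan-2-yl)ethyl]cyclopent-2-en-1-one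
Product: 23 (1S,2S,5R)-1-methyl-5-[2-(2,5,5-trimethyl-1,3-dioxan-2-yl)ethyl]cyclopent-3-ene-1,2-diol
Conditions: NaBH4, CeCl3·7H2O, MeOH, −78 °C
Reagents that add atoms: none
Why: Luche 1,2-reduction, in which hydride should approach C24 from the face of the small C25 hydroxyl and away from the C25 methyl and the C21 arm, so that the new hydroxyl is cis to both carbon groups (trans diol).

Step 15
Reactants: 23 (1S,2S,5R)-1-methyl-5-[2-(2,5,5-trimethyl-1,3-dioxan-2-yl)ethyl]cyclopent-3-ene-1,2-diol; 24 isobutyryl chloride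
Product: 25 (1S,4R,5S)-5-hydroxy-5-methyl-4-[2-(2,5,5-trimethyl-1,3-dioxan-2-yl)ethyl]cyclopent-2-en-1-yl 2-methylpropanoate
Conditions: pyridine, DMAP (cat.), CH2Cl2, 0 °C
Reagents that add atoms: none
Why: Acylation under nucleophilic catalysis should take only the secondary allylic hydroxyl at C24, the tertiary C25 hydroxyl being too hindered.

Step 16
Reactants: 25 (1S,4R,5S)-5-hydroxy-5-methyl-4-[2-(2,5,5-trimethyl-1,3-dioxan-2-yl)ethyl]cyclopent-2-en-1-yl 2-methylpropanoate
Product: 26 (1S,4R,5S)-5-methyl-5-(triethylsilyloxy)-4-[2-(2,5,5-trimethyl-1,3-dioxan-2-yl)ethyl]cyclopent-2-en-1-yl 2-methylpropanoate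
Conditions: Et3SiOTf, 2,6-lutidine, CH2Cl2, −40 to 0 °C
Reagents that add atoms: triethylsilyl trifluoromethanesulfonate, CC[Si](CC)(CC)OS(=O)(=O)C(F)(F)F
Why: Silylation of the tertiary alcohol with a silyl triflate and a hindered base, which tolerates ester and ketal, removes the acidic hydroxyl and the risk of acyl migration before the enolate step.

Step 17
Reactants: 26 (1S,4R,5S)-5-methyl-5-(triethylsilyloxy)-4-[2-(2,5,5-trimethyl-1,3-dioxan-2-yl)ethyl]cyclopent-2-en-1-yl 2-methylpropanoate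
Product: 29 2-methyl-2-{(1R,4R,5R)-4-methyl-4-(triethylsilyloxy)-5-[2-(2,5,5-trimethyl-1,3-dioxan-2-yl)ethyl]cyclopent-2-en-1-yl}propanoic acid, via silyl ketene acetal 27 (not isolated), via trimethylsilyl ester 28 (not isolated)
Conditions: LiN(i-Pr)2, Me3SiCl, Et3N, THF, −78 °C to 60 °C; aq. citric acid
Reagents that add atoms: none
Why: Ireland–Claisen rearrangement, in which the isobutyrate silyl ketene acetal (no E/Z issue) shifts suprafacially across C24–C23=C22, so the C22–C28 bond and the quaternary C28 must form on the face of the C24 oxygen, cis to the C21 arm, a relationship that an intermolecular addition beside that arm would not give.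

Step 18
Reactants: 29 2-methyl-2-{(1R,4R,5R)-4-methyl-4-(triethylsilyloxy)-5-[2-(2,5,5-trimethyl-1,3-dioxan-2-yl)ethyl]cyclopent-2-en-1-yl}propanoic acid
Product: 30 2-methyl-2-{(1R,2R,3R)-3-methyl-3-(triethylsilyloxy)-2-[2-(2,5,5-trimethyl-1,3-dioxan-2-yl)ethyl]cyclopentyl}propanoic acid
Conditions: H2 (1 atm), Pd/C, EtOAc, rt
Reagents that add atoms: none
Why: Heterogeneous hydrogenation saturates the disubstituted C23=C24 alkene, which has done its work, and creates no stereocentre.

Step 19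
Reactants: 30 2-methyl-2-{(1R,2R,3R)-3-methyl-3-(triethylsilyloxy)-2-[2-(2,5,5-trimethyl-1,3-dioxan-2-yl)ethyl]cyclopentyl}propanoic acid
Product: 32 N-methoxy-N,2-dimethyl-2-{(1R,2R,3R)-3-methyl-3-(triethylsilyloxy)-2-[2-(2,5,5-trimethyl-1,3-dioxan-2-yl)ethyl]cyclopentyl}propanamide, via acid chloride 31 (not isolated)
Conditions: 1-chloro-N,N,2-trimethylprop-1-en-1-amine, CH2Cl2, 0 °C to rt; then MeNH(OMe)·HCl, i-Pr2NEt, DMAP (cat.), rt
Reagents that add atoms: N,O-dimethylhydroxylamine hydrochloride, CNOC.Cl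
Why: Acid chloride formation with a chloroenamine under neutral conditions and aminolysis should convert the hindered acid into the Weinreb amide without acid that would endanger the ketal or the silyl ether.

Step 20
Reactants: 13 (3R,5aR,6R,7S,9aR)-6-(2-iodoethyl)-2,2,5a,7-tetramethyl-3,7-bis(triethylsilyloxy)decahydro-1-benzoxepine; 32 N-methoxy-N,2-dimethyl-2-{(1R,2R,3R)-3-methyl-3-(triethylsilyloxy)-2-[2-(2,5,5-trimethyl-1,3-dioxan-2-yl)ethyl]cyclopentyl}propanamide
Product: 34 4-methyl-4-{(1R,2R,3R)-3-methyl-3-(triethylsilyloxy)-2-[2-(2,5,5-trimethyl-1,3-dioxan-2-yl)ethyl]cyclopentyl}-1-[(3R,5aR,6R,7S,9aR)-2,2,5a,7-tetramethyl-3,7-bis(triethylsilyloxy)decahydro-1-benzoxepin-6-yl]pentan-3-one, via alkyllithium 33 (not isolated)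
Conditions: 13 (1.3 equiv), t-BuLi (2.6 equiv), Et2O/pentane, −78 °C; then 32, −78 to 0 °C; aq. NH4Cl
Reagents that add atoms: none
Why: Iodine–lithium exchange followed by Weinreb ketone synthesis, in which the primary alkyllithium adds once to the N-methoxy-N-methylamide and the chelated tetrahedral adduct survives until work-up, so the hindered C14 ketone and the C13–C14 bond form without over-addition.

Step 21
Reactants: 34 4-methyl-4-{(1R,2R,3R)-3-methyl-3-(triethylsilyloxy)-2-[2-(2,5,5-trimethyl-1,3-dioxan-2-yl)ethyl]cyclopentyl}-1-[(3R,5aR,6R,7S,9aR)-2,2,5a,7-tetramethyl-3,7-bis(triethylsilyloxy)decahydro-1-benzoxepin-6-yl]pentan-3-one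
Product: 35 4-methyl-4-[(1R,2R,3R)-3-methyl-2-(3-oxobutyl)-3-(triethylsilyloxy)cyclopentyl]-1-[(3R,5aR,6R,7S,9aR)-2,2,5a,7-tetramethyl-3,7-bis(triethylsilyloxy)decahydro-1-benzoxepin-6-yl]pentan-3-one (seco-ring-C diketone)
Conditions: PPTS (cat.), acetone/H2O 9:1, 45 °C
Reagents that add atoms: water, O
Why: Mild acid-catalysed ketal hydrolysis releases the C16 methyl ketone, the 1,3-dioxane being much more acid-labile than the hindered triethylsilyl ethers, and no carbon alpha to either carbonyl is stereogenic.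

Step 22
Reactants: 35 4-methyl-4-[(1R,2R,3R)-3-methyl-2-(3-oxobutyl)-3-(triethylsilyloxy)cyclopentyl]-1-[(3R,5aR,6R,7S,9aR)-2,2,5a,7-tetramethyl-3,7-bis(triethylsilyloxy)decahydro-1-benzoxepin-6-yl]pentan-3-one
Product: 37 tris(triethylsilyl) ether of the C14=C16 cycloheptene carrying rings A to D (full carbon skeleton of the target), via titanium pinacolate 36 (not isolated)
Conditions: TiCl3(DME)1.5, Zn–Cu, DME, reflux; 35 added by syringe pump over 30 h (final concentration about 0.002 M)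
Reagents that add atoms: none
Why: Electron transfer from low-valent titanium to both carbonyls gives titanium-bound ketyls that couple to the pinacolate 36, which is then deoxygenated on the titanium surface to the C14=C16 alkene. The closest known reaction type is the intramolecular McMurry coupling of diketones to tetrasubstituted cycloalkenes, seven-membered rings included. Ring C closes as a seven-membered carbonyl–carbonyl coupling, helped by the cis arrangement of the two carbonyl-bearing arms on C21 and C22 of ring D. No stereocentre is formed, and C21, C22 and C25 cannot epimerise because none of them is alpha to a carbonyl. The step needs intramolecular over intermolecular coupling, which slow addition at high dilution should secure, and tolerance of the neopentyl C14 ketone, the silyl ethers and the oxepane, none of which carries a group that low-valent titanium reduces.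

Step 23
Reactants: 37 tris(triethylsilyl) ether of the C14=C16 cycloheptene
Product: 38 tris(triethylsilyl) ether of the C18 ketone (enone C18(=O)–C16=C14)
Conditions: Rh2(cap)4 (1 mol%), t-BuOOH, K2CO3, CH2Cl2, rt
Reagents that add atoms: tert-butyl hydroperoxide, CC(C)(C)OO
Why: Radical allylic C–H oxidation with dirhodium caprolactamate and the hydroperoxide, in which abstraction at the ring methylene C18 gives an unstrained allyl radical whereas a planar radical at C13 would clash with the C17 methyl or the gem-dimethyl group on C28, so the enone should form at C18.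

Step 24
Reactants: 38 tris(triethylsilyl) ether of the C18 ketone
Product: 39 tris(triethylsilyl) ether of the (18R)-allylic alcohol
Conditions: (S)-2-methyl-CBS-oxazaborolidine (0.5 equiv), BH3·SMe2, THF, −30 °C; MeOH
Reagents that add atoms: none
Why: Corey–Bakshi–Shibata reduction, in which the oxazaborolidine binds the ketone with the alkenyl carbon C16 as the large group and delivers hydride to one face, so the catalyst should set C18 as R.

Step 25
Reactants: 39 tris(triethylsilyl) ether of the (18R)-allylic alcohol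
Product: 40 8,25,35-tris-O-(triethylsilyl) derivative of the target (14,16-epoxide cis to the C18 hydroxyl)
Conditions: VO(acac)2 (5 mol%), t-BuOOH, CH2Cl2, 0 °C to rt
Reagents that add atoms: tert-butyl hydroperoxide, CC(C)(C)OO
Why: Vanadium-catalysed hydroxyl-directed epoxidation of a cyclic allylic alcohol, in which the vanadate ester of the C18 hydroxyl delivers the peroxide oxygen to the same face of the C14=C16 alkene and so sets C14 and C16.

Step 26
Reactants: 40 8,25,35-tris-O-(triethylsilyl) derivative of the target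
Product: 41 CNP0203623.2 (target)
Conditions: Bu4NF, THF, 0 °C to rt; aq. NH4Cl
Reagents that add atoms: none
Why: Fluoride-mediated desilylation should remove the three triethylsilyl ethers under non-acidic conditions that spare the tetrasubstituted epoxide, and the C18 hydroxyl, being cis to the epoxide, cannot open it from the rear.

Compound list

1 | geranyl bromide | CC(C)=CCC/C(C)=C/CBr | starting material
2 | dimethyl (2-oxopropyl)phosphonate | CC(=O)CP(=O)(OC)OC | starting material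
3 | sodium lithium dianion of 2 | [Na+].[Li+].[CH2-]C(=O)[CH-]P(=O)(OC)OC | intermediate
4 | dimethyl [(5E)-6,10-dimethyl-2-oxoundeca-5,9-dien-1-yl]phosphonate | CC(C)=CCC/C(C)=C/CCC(=O)CP(=O)(OC)OC | intermediate
5 | benzyloxyacetaldehyde | O=CCOCc1ccccc1 | starting material
6 | (2E,7E)-1-(benzyloxy)-8,12-dimethyltrideca-2,7,11-trien-4-one | CC(C)=CCC/C(C)=C/CCC(=O)/C=C/COCc1ccccc1 | intermediate
7 | (2E)-1-(benzyloxy)-6-[(2R,3R)-3-{2-[(2R)-3,3-dimethyloxiran-2-yl]ethyl}-3-methyloxiran-2-yl]hex-2-en-4-one | CC1(C)O[C@@H]1CC[C@@]2(C)O[C@@H]2CCC(=O)/C=C/COCc3ccccc3 | intermediate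
8 | (Z)-triethylsilyl enol ether of the saturated diepoxy ketone (C8=C11) | CC1(C)O[C@@H]1CC[C@@]2(C)O[C@@H]2CC/C(O[Si](CC)(CC)CC)=C/CCOCc3ccccc3 | intermediate
9 | (3R,5aR,6R,9aR)-6-[2-(benzyloxy)ethyl]-2,2,5a-trimethyl-3-(triethylsilyloxy)octahydro-1-benzoxepin-7(2H)-one (trans-fused) | CC1(C)O[C@@H]2CCC(=O)[C@H](CCOCc3ccccc3)[C@@]2(C)CC[C@H]1O[Si](CC)(CC)CC | intermediate
10 | (3R,5aR,6R,7S,9aR)-6-[2-(benzyloxy)ethyl]-2,2,5a,7-tetramethyl-3-(triethylsilyloxy)decahydro-1-benzoxepin-7-ol | CC1(C)O[C@@H]2CC[C@](C)(O)[C@H](CCOCc3ccccc3)[C@@]2(C)CC[C@H]1O[Si](CC)(CC)CC | intermediate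
11 | (3R,5aR,6R,7S,9aR)-6-[2-(benzyloxy)ethyl]-2,2,5a,7-tetramethyl-3,7-bis(triethylsilyloxy)decahydro-1-benzoxepine | CC1(C)O[C@@H]2CC[C@](C)(O[Si](CC)(CC)CC)[C@H](CCOCc3ccccc3)[C@@]2(C)CC[C@H]1O[Si](CC)(CC)CC | intermediate
12 | 2-[(3R,5aR,6R,7S,9aR)-2,2,5a,7-tetramethyl-3,7-bis(triethylsilyloxy)decahydro-1-benzoxepin-6-yl]ethanol | CC1(C)O[C@@H]2CC[C@](C)(O[Si](CC)(CC)CC)[C@H](CCO)[C@@]2(C)CC[C@H]1O[Si](CC)(CC)CC | intermediate
13 | (3R,5aR,6R,7S,9aR)-6-(2-iodoethyl)-2,2,5a,7-tetramethyl-3,7-bis(triethylsilyloxy)decahydro-1-benzoxepine | CC1(C)O[C@@H]2CC[C@](C)(O[Si](CC)(CC)CC)[C@H](CCI)[C@@]2(C)CC[C@H]1O[Si](CC)(CC)CC | intermediate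
14 | (S)-4-(tert-butyldimethylsilyloxy)cyclopent-2-en-1-one | O=C1C=C[C@@H](O[Si](C)(C)C(C)(C)C)C1 | starting material
15 | (S)-4-(tert-butyldimethylsilyloxy)-2-iodocyclopent-2-en-1-one | O=C1C(I)=C[C@@H](O[Si](C)(C)C(C)(C)C)C1 | intermediate
16 | (S)-4-(tert-butyldimethylsilyloxy)-2-methylcyclopent-2-en-1-one | O=C1C(C)=C[C@@H](O[Si](C)(C)C(C)(C)C)C1 | intermediate
17 | 2-(2-bromoethyl)-2,5,5-trimethyl-1,3-dioxane | CC1(CCBr)OCC(C)(C)CO1 | starting material
18 | [2-(2,5,5-trimethyl-1,3-dioxan-2-yl)ethyl]magnesium bromide | CC1(CC[Mg]Br)OCC(C)(C)CO1 | intermediate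
19 | trimethylsilyl enol ether (C24=C25), side chain on C21 trans to the silyloxy group on C22 | C[Si](C)(C)OC1=C(C)[C@H](CCC2(C)OCC(C)(C)CO2)[C@@H](O[Si](C)(C)C(C)(C)C)C1 | intermediate
20 | 2-methyl-2-(trimethylsilyloxy)-3-(side chain)-4-(tert-butyldimethylsilyloxy)cyclopentanone, C25 oxygen trans to the side chain | O=C1C[C@H](O[Si](C)(C)C(C)(C)C)[C@@H](CCC2(C)OCC(C)(C)CO2)[C@]1(C)O[Si](C)(C)C | intermediate
21 | trimethylsilyl ether of 22 | O=C1C=C[C@@H](CCC2(C)OCC(C)(C)CO2)[C@]1(C)O[Si](C)(C)C | intermediate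
22 | (4R,5S)-5-hydroxy-5-methyl-4-[2-(2,5,5-trimethyl-1,3-dioxan-2-yl)ethyl]cyclopent-2-en-1-one | O=C1C=C[C@@H](CCC2(C)OCC(C)(C)CO2)[C@]1(C)O | intermediate
23 | (1S,2S,5R)-1-methyl-5-[2-(2,5,5-trimethyl-1,3-dioxan-2-yl)ethyl]cyclopent-3-ene-1,2-diol | O[C@H]1C=C[C@@H](CCC2(C)OCC(C)(C)CO2)[C@]1(C)O | intermediate
24 | isobutyryl chloride | CC(C)C(=O)Cl | starting material
25 | (1S,4R,5S)-5-hydroxy-5-methyl-4-[2-(2,5,5-trimethyl-1,3-dioxan-2-yl)ethyl]cyclopent-2-en-1-yl 2-methylpropanoate | CC(C)C(=O)O[C@H]1C=C[C@@H](CCC2(C)OCC(C)(C)CO2)[C@]1(C)O | intermediate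
26 | (1S,4R,5S)-5-methyl-5-(triethylsilyloxy)-4-[2-(2,5,5-trimethyl-1,3-dioxan-2-yl)ethyl]cyclopent-2-en-1-yl 2-methylpropanoate | CC(C)C(=O)O[C@H]1C=C[C@@H](CCC2(C)OCC(C)(C)CO2)[C@]1(C)O[Si](CC)(CC)CC | intermediate
27 | trimethylsilyl ketene acetal of 26 | CC(C)=C(O[Si](C)(C)C)O[C@H]1C=C[C@@H](CCC2(C)OCC(C)(C)CO2)[C@]1(C)O[Si](CC)(CC)CC | intermediate
28 | trimethylsilyl ester of 29 | C[Si](C)(C)OC(=O)C(C)(C)[C@@H]1C=C[C@@](C)(O[Si](CC)(CC)CC)[C@@H]1CCC2(C)OCC(C)(C)CO2 | intermediate
29 | 2-methyl-2-{(1R,4R,5R)-4-methyl-4-(triethylsilyloxy)-5-[2-(2,5,5-trimethyl-1,3-dioxan-2-yl)ethyl]cyclopent-2-en-1-yl}propanoic acid | OC(=O)C(C)(C)[C@@H]1C=C[C@@](C)(O[Si](CC)(CC)CC)[C@@H]1CCC2(C)OCC(C)(C)CO2 | intermediate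
30 | 2-methyl-2-{(1R,2R,3R)-3-methyl-3-(triethylsilyloxy)-2-[2-(2,5,5-trimethyl-1,3-dioxan-2-yl)ethyl]cyclopentyl}propanoic acid | OC(=O)C(C)(C)[C@@H]1CC[C@@](C)(O[Si](CC)(CC)CC)[C@@H]1CCC2(C)OCC(C)(C)CO2 | intermediate
31 | acid chloride of 30 | ClC(=O)C(C)(C)[C@@H]1CC[C@@](C)(O[Si](CC)(CC)CC)[C@@H]1CCC2(C)OCC(C)(C)CO2 | intermediate
32 | N-methoxy-N,2-dimethyl-2-{(1R,2R,3R)-3-methyl-3-(triethylsilyloxy)-2-[2-(2,5,5-trimethyl-1,3-dioxan-2-yl)ethyl]cyclopentyl}propanamide | CON(C)C(=O)C(C)(C)[C@@H]1CC[C@@](C)(O[Si](CC)(CC)CC)[C@@H]1CCC2(C)OCC(C)(C)CO2 | intermediate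
33 | {2-[(3R,5aR,6R,7S,9aR)-2,2,5a,7-tetramethyl-3,7-bis(triethylsilyloxy)decahydro-1-benzoxepin-6-yl]ethyl}lithium | CC1(C)O[C@@H]2CC[C@](C)(O[Si](CC)(CC)CC)[C@H](CC[Li])[C@@]2(C)CC[C@H]1O[Si](CC)(CC)CC | intermediate
34 | coupled C14 ketone with the C16 ketone as its 5,5-dimethyl-1,3-dioxane ketal | CC1(C)O[C@@H]2CC[C@](C)(O[Si](CC)(CC)CC)[C@H](CCC(=O)C(C)(C)[C@@H]3CC[C@@](C)(O[Si](CC)(CC)CC)[C@@H]3CCC4(C)OCC(C)(C)CO4)[C@@]2(C)CC[C@H]1O[Si](CC)(CC)CC | intermediate
35 | seco-ring-C diketone (C14 and C16 ketones; rings A, B and D; three triethylsilyl ethers) | CC1(C)O[C@@H]2CC[C@](C)(O[Si](CC)(CC)CC)[C@H](CCC(=O)C(C)(C)[C@@H]3CC[C@@](C)(O[Si](CC)(CC)CC)[C@@H]3CCC(C)=O)[C@@]2(C)CC[C@H]1O[Si](CC)(CC)CC | intermediate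
36 | titanium pinacolate of 35 (drawn as the titanium-bound 14,16-diolate; C14 and C16 unassigned) | CC1(C)O[C@@H]2CC[C@](C)(O[Si](CC)(CC)CC)[C@H](CCC3([O-])C(C)([O-])CC[C@@H]4[C@@H](CC[C@@]4(C)O[Si](CC)(CC)CC)C3(C)C)[C@@]2(C)CC[C@H]1O[Si](CC)(CC)CC | intermediate
37 | tris(triethylsilyl) ether of the tetrasubstituted C14=C16 cycloheptene (rings A to D) | CC1(C)O[C@@H]2CC[C@](C)(O[Si](CC)(CC)CC)[C@H](CCC3=C(C)CC[C@@H]4[C@@H](CC[C@@]4(C)O[Si](CC)(CC)CC)C3(C)C)[C@@]2(C)CC[C@H]1O[Si](CC)(CC)CC | intermediate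
38 | tris(triethylsilyl) ether of the C18 enone | CC1(C)O[C@@H]2CC[C@](C)(O[Si](CC)(CC)CC)[C@H](CCC3=C(C)C(=O)C[C@@H]4[C@@H](CC[C@@]4(C)O[Si](CC)(CC)CC)C3(C)C)[C@@]2(C)CC[C@H]1O[Si](CC)(CC)CC | intermediate
39 | tris(triethylsilyl) ether of the (18R)-allylic alcohol | CC1(C)O[C@@H]2CC[C@](C)(O[Si](CC)(CC)CC)[C@H](CCC3=C(C)[C@H](O)C[C@@H]4[C@@H](CC[C@@]4(C)O[Si](CC)(CC)CC)C3(C)C)[C@@]2(C)CC[C@H]1O[Si](CC)(CC)CC | intermediate
40 | 8,25,35-tris-O-(triethylsilyl) derivative of the target | CC1(C)O[C@@H]2CC[C@](C)(O[Si](CC)(CC)CC)[C@H](CC[C@@]34O[C@]3(C)[C@H](O)C[C@@H]3[C@@H](CC[C@@]3(C)O[Si](CC)(CC)CC)C4(C)C)[C@@]2(C)CC[C@H]1O[Si](CC)(CC)CC | intermediate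
41 | CNP0203623.2 | CC1(C)O[C@@H]2CC[C@](C)(O)[C@H](CC[C@@]34O[C@]3(C)[C@H](O)C[C@@H]3[C@@H](CC[C@@]3(C)O)C4(C)C)[C@@]2(C)CC[C@H]1O | target

Total step count: 26.
Longest linear sequence: 17 steps (steps 10 to 26, from 14 to 41). The other branch runs through steps 1 to 9 and joins at step 20.

Steps most likely to fail

Step 22. The pinacolate may form but resist deoxygenation at the neopentyl C14 centre, or the ketyls may be reduced to alcohols or couple between molecules. The fallback sets out from 35 and separates ring closure from deoxygenation. SmI2 in THF with HMPA and t-BuOH would close ring C by ketyl–carbonyl coupling to the cis-14,16-diol F1. Thiocarbonyldiimidazole in hot toluene would convert it into the cyclic thionocarbonate F2. Corey–Winter fragmentation with 1,3-dimethyl-2-phenyl-1,3,2-diazaphospholidine at 40 °C would then return the route at 37.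

Step 5. The Lewis acid may ionise an epoxide before a nucleophile is in reach, which leads to hydride shift and ketone formation, or the trisubstituted silyl enol ether may be lost by protodesilylation before it can terminate the cascade. The fallback sets out from 4 and closes ring B with a stabilised enol before the side chain is attached. Shi epoxidation of 4 would give the diepoxy β-ketophosphonate F3. Et3SiOTf with 2,6-di-tert-butyl-4-methylpyridine would silylate the enol in situ and trigger the same oxa- then carbacyclisation to the bicyclic β-ketophosphonate F4. Horner–Wadsworth–Emmons reaction of F4 with 5 (LiCl, DBU) would give the exocyclic enone F5. Conjugate reduction with [(Ph3P)CuH]6 and protonation to the equatorial C11 epimer would return the route at 9.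

Step 23. Hydrogen abstraction may not discriminate between C18, C13 and C17, or the enone may be oxidised further. The fallback sets out from 37 and replaces the radical oxidation by a pericyclic hydroxylation. SeO2 (catalytic) with t-BuOOH in CH2Cl2 would react by an ene reaction and a 2,3-sigmatropic shift, which favours ring methylene groups, to give the C18 allylic alcohols F6 as an epimer mixture. MnO2 would oxidise them to the enone and return the route at 38.

Further compounds

F1 | step 22 | cis-14,16-diol of the closed ring C (three triethylsilyl ethers; C14 and C16 not assigned) | CC1(C)O[C@@H]2CC[C@](C)(O[Si](CC)(CC)CC)[C@H](CCC3(O)C(C)(O)CC[C@@H]4[C@@H](CC[C@@]4(C)O[Si](CC)(CC)CC)C3(C)C)[C@@]2(C)CC[C@H]1O[Si](CC)(CC)CC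
F2 | step 22 | cyclic 14,16-thionocarbonate of F1 | CC1(C)O[C@@H]2CC[C@](C)(O[Si](CC)(CC)CC)[C@H](CCC34OC(=S)OC3(C)CC[C@@H]3[C@@H](CC[C@@]3(C)O[Si](CC)(CC)CC)C4(C)C)[C@@]2(C)CC[C@H]1O[Si](CC)(CC)CC
F3 | step 5 | dimethyl {4-[(2R,3R)-3-{2-[(2R)-3,3-dimethyloxiran-2-yl]ethyl}-3-methyloxiran-2-yl]-2-oxobutyl}phosphonate | CC1(C)O[C@@H]1CC[C@@]2(C)O[C@@H]2CCC(=O)CP(=O)(OC)OC
F4 | step 5 | dimethyl [(3R,5aS,9aR)-2,2,5a-trimethyl-7-oxo-3-(triethylsilyloxy)decahydro-1-benzoxepin-6-yl]phosphonate (C6 epimerisable) | CC1(C)O[C@@H]2CCC(=O)C(P(=O)(OC)OC)[C@@]2(C)CC[C@H]1O[Si](CC)(CC)CC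
F5 | step 5 | (3R,5aR,9aR)-6-[2-(benzyloxy)ethylidene]-2,2,5a-trimethyl-3-(triethylsilyloxy)octahydro-1-benzoxepin-7(2H)-one (alkene geometry not assigned) | CC1(C)O[C@@H]2CCC(=O)C(=CCOCc3ccccc3)[C@@]2(C)CC[C@H]1O[Si](CC)(CC)CC
F6 | step 23 | tris(triethylsilyl) ether of the C18 allylic alcohols (both C18 epimers) | CC1(C)O[C@@H]2CC[C@](C)(O[Si](CC)(CC)CC)[C@H](CCC3=C(C)C(O)C[C@@H]4[C@@H](CC[C@@]4(C)O[Si](CC)(CC)CC)C3(C)C)[C@@]2(C)CC[C@H]1O[Si](CC)(CC)CC
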